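**Retrosynthetic overview**
- Numbering: ring A (ester ring) is C1 CO2Me, C2 Me, C3 O-aryl, C4 OH, C5 Me, C6 OH; ring B (acid ring) is C1' O-aryl, C2' CHO, C3' OH, C4' Cl, C5' Me, C6' CO2H.
- The strategy rests on ring A: its alternating O/C substituents are those of a folded tetraketide with one extra C-methyl, and in the unfolded chain C3 is a saturated carbon between the C2 and C4 carbonyls. The ring B oxygen can therefore be attached at C3 by simple substitution before ring A exists.
- Endgame: the target comes from a diaryl ether with ring A complete, by formylation at C2' (the only unsubstituted ring carbon) and one BCl3 step that frees the C3' hydroxyl and the C6' acid.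
- Ring A: disconnect C1–C2 (aldol, then aromatization) to an aryloxy 3,5,7-triketo ester whose C2 ketone is masked as a dioxolane. The chain comes from C4–C5 dianion aldol plus oxidation, and C3–O from SN2 of the ring B phenol on methyl 2-chloro-3-oxobutanoate.
- Ring order: ring B is carried from orsellinic acid (benzyl ester, C4' chlorination, C3' O-methylation); ring A is the only ring formed, in step 9.

Key step: step 9

Remark: the ring B acid is carried as a benzyl ester and the C3' oxygen as a methyl ether, since both tolerate aqueous acid, mild base and TiCl4 and both fall in the final BCl3 step; compounds 6 to 14 are racemic or stereoisomer/tautomer mixtures whose sp3 centres all vanish on aromatization.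

**Route**

Step 1
Reactants: 1 orsellinic acid (2,4-dihydroxy-6-methylbenzoic acid)
Product: 2 benzyl 2,4-dihydroxy-6-methylbenzoate
Conditions: BnBr, KHCO3, DMF, rt
Reagents that add atoms: benzyl bromide, BrCc1ccccc1
Why: Carboxylate O-alkylation (SN2 esterification) under bicarbonate, which is too weak a base to ionize the phenols, so only the acid should be benzylated, and room temperature avoids decarboxylation of the acid.

Step 2
Reactants: 2 benzyl 2,4-dihydroxy-6-methylbenzoate
Product: 3 benzyl 3-chloro-4,6-dihydroxy-2-methylbenzoate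
Conditions: SO2Cl2 (1 equiv), Et2O, 0 °C to rt
Reagents that add atoms: sulfuryl chloride, O=S(=O)(Cl)Cl
Why: Electrophilic aromatic chlorination, expected to enter C4' (para to the ester-chelated C1' hydroxyl, ortho to the free C3' hydroxyl) as is usual for orsellinate esters; one equivalent at low temperature limits dichlorination, and the minor C2' chloro isomer is removed by crystallization.

Step 3
Reactants: 3 benzyl 3-chloro-4,6-dihydroxy-2-methylbenzoate
Product: 4 benzyl 3-chloro-6-hydroxy-4-methoxy-2-methylbenzoate
Conditions: MeI (1.1 equiv), K2CO3, acetone, rt to 40 °C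
Reagents that add atoms: iodomethane, CI
Why: Williamson etherification; the C3' hydroxyl is the more acidic one and is not hydrogen-bonded, whereas the C1' hydroxyl is chelated to the benzyl ester, so one equivalent of MeI should methylate the C3' oxygen only.

Step 4
Reactants: 4 benzyl 3-chloro-6-hydroxy-4-methoxy-2-methylbenzoate; 5 methyl 2-chloro-3-oxobutanoate
Product: 6 methyl 2-[2-(benzyloxycarbonyl)-4-chloro-5-methoxy-3-methylphenoxy]-3-oxobutanoate (racemic)
Conditions: K2CO3, KI (cat.), DMF, 50 °C; dilute HCl work-up
Reagents that add atoms: none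
Why: Williamson-type SN2 displacement of the doubly carbonyl-activated secondary chloride by the phenoxide of 4 places the ring B oxygen on the future C3 of ring A at a saturated carbon, so no hindered aryl–oxygen coupling is ever needed; the new stereocenter is racemic and is erased later.

Step 5
Reactants: 6 methyl 2-[2-(benzyloxycarbonyl)-4-chloro-5-methoxy-3-methylphenoxy]-3-oxobutanoate
Product: 7 methyl 2-[2-(benzyloxycarbonyl)-4-chloro-5-methoxy-3-methylphenoxy]-2-(2-methyl-1,3-dioxolan-2-yl)acetate (racemic)
Conditions: TMSOCH2CH2OTMS, TMSOTf (cat.), CH2Cl2, −78 to −20 °C; pyridine quench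
Reagents that add atoms: 1,2-bis(trimethylsilyloxy)ethane, C[Si](C)(C)OCCO[Si](C)(C)C
Why: Noyori ketalization, driven by formation of hexamethyldisiloxane, masks the ketone at low temperature and avoids hot protic acid, which could transesterify the methyl ester or cyclize the aryloxy keto ester onto C2' to a benzofuran.

Step 6
Reactants: 7 methyl 2-[2-(benzyloxycarbonyl)-4-chloro-5-methoxy-3-methylphenoxy]-2-(2-methyl-1,3-dioxolan-2-yl)acetate
Product: 8 benzyl 3-chloro-4-methoxy-2-methyl-6-[1-(2-methyl-1,3-dioxolan-2-yl)-2-oxoethoxy]benzoate (racemic)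
Conditions: i-Bu2AlH (1.1 equiv), CH2Cl2, −78 °C; MeOH, then aq. KNaC4H4O6 (potassium sodium tartrate)
Reagents that add atoms: none
Why: Partial ester reduction with i-Bu2AlH; the α-aryloxy and dioxolane oxygens chelate aluminium and hold the tetrahedral hemiacetal until work-up, while the di-ortho-substituted aryl benzyl ester is too hindered to react at −78 °C.

Step 7
Reactants: 8 benzyl 3-chloro-4-methoxy-2-methyl-6-[1-(2-methyl-1,3-dioxolan-2-yl)-2-oxoethoxy]benzoate; 9 methyl 3-oxopentanoate
Product: 11 methyl 6-[2-(benzyloxycarbonyl)-4-chloro-5-methoxy-3-methylphenoxy]-5-hydroxy-4-methyl-6-(2-methyl-1,3-dioxolan-2-yl)-3-oxohexanoate (diastereomer mixture), via dilithium dianion of methyl 3-oxopentanoate 10 (not isolated)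
Conditions: 9, LiN(i-Pr)2 (2.1 equiv), THF, 0 °C; then 8, −78 °C; aq. NH4Cl
Reagents that add atoms: none
Why: Weiler dianion aldol addition; the γ-carbanion of 10 adds to the aldehyde faster than it can deprotonate it, forming the C4–C5 bond of the future ring A far more reliably than acylation of the same dianion with the hindered, enolizable ester 7, and the three uncontrolled stereocenters are all removed later.

Step 8
Reactants: 11 methyl 6-[2-(benzyloxycarbonyl)-4-chloro-5-methoxy-3-methylphenoxy]-5-hydroxy-4-methyl-6-(2-methyl-1,3-dioxolan-2-yl)-3-oxohexanoate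
Product: 12 methyl 6-[2-(benzyloxycarbonyl)-4-chloro-5-methoxy-3-methylphenoxy]-4-methyl-6-(2-methyl-1,3-dioxolan-2-yl)-3,5-dioxohexanoate (stereoisomer and enol mixture)
Conditions: Dess–Martin periodinane (1.2 equiv), NaHCO3, CH2Cl2, 0 °C to rt; aq. Na2S2O3
Reagents that add atoms: none
Why: Dess–Martin oxidation of the secondary alcohol should give the 3,5-diketo ester under buffered, neutral conditions that leave the dioxolane, the benzyl ester and, with only a slight excess of oxidant, the acidic methylene untouched.

Step 9
Reactants: 12 methyl 6-[2-(benzyloxycarbonyl)-4-chloro-5-methoxy-3-methylphenoxy]-4-methyl-6-(2-methyl-1,3-dioxolan-2-yl)-3,5-dioxohexanoate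
Product: 15 methyl 3-[2-(benzyloxycarbonyl)-4-chloro-5-methoxy-3-methylphenoxy]-4,6-dihydroxy-2,5-dimethylbenzoate, via free triketo ester 13 (not isolated), via cyclic aldol adduct 14 (not isolated)
Conditions: 1 M aq. HCl/THF, 40 °C; then K2CO3 to pH 10, 0 °C to rt; then HCl to pH 1, rt
Reagents that add atoms: none
Why: Dilute aqueous acid hydrolyses the dioxolane to the methyl ketone and gives the 3,5,7-triketo ester 13; at pH 10 the enolate of the C1 methylene, the only carbon flanked by the ester and a ketone, adds to the C2 ketone to give 14, and on re-acidification two dehydration/tautomerization events should deliver the benzenoid ring at the correct oxidation level, so no oxidant is required. The closest known reaction is the biomimetic aldol cyclization of 3,5,7-triketo esters to orsellinate esters. Ring A closes in the 6-(enolexo)-exo-trig mode. No stereocenter survives, since every sp3 centre of 12 to 14 becomes an aromatic carbon. The step needs C1-to-C2 carbon attack to beat closure through an enol oxygen (4-pyranone from the 1,3,5-triketone, 2-pyranone by attack on the ester) and aldol attack of the terminal methyl on C6; a brief, dilute, aqueous acid stage followed by closure in mild base disfavours the O-closures, and the much higher acidity of C1 over the ketone methyl secures the second point. Claisen attack of C3 on the ester would create a quaternary centre that cannot aromatize and is reversible, and the hindered benzyl ester and the C3 aryl ether are inert in both stages.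

Step 10
Reactants: 15 methyl 3-[2-(benzyloxycarbonyl)-4-chloro-5-methoxy-3-methylphenoxy]-4,6-dihydroxy-2,5-dimethylbenzoate
Product: 16 methyl 3-[2-(benzyloxycarbonyl)-4-chloro-6-formyl-5-methoxy-3-methylphenoxy]-4,6-dihydroxy-2,5-dimethylbenzoate
Conditions: Cl2CHOMe, TiCl4 (excess), CH2Cl2, −78 to 0 °C; then 1 M aq. HCl, rt
Reagents that add atoms: dichloromethyl methyl ether, COC(Cl)Cl; water, O
Why: Rieche formylation; the TiCl4-activated dichloromethyl ether should attack C2', the only unsubstituted ring carbon in the molecule, which is ortho to both ring B ether oxygens and para to the C5' methyl, and the resulting chloro ether, like any titanium phenoxide or aryl formate formed on ring A, is hydrolysed in the acidic work-up.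

Step 11
Reactants: 16 methyl 3-[2-(benzyloxycarbonyl)-4-chloro-6-formyl-5-methoxy-3-methylphenoxy]-4,6-dihydroxy-2,5-dimethylbenzoate
Product: 17 3-chloro-6-[2,4-dihydroxy-5-(methoxycarbonyl)-3,6-dimethylphenoxy]-5-formyl-4-hydroxy-2-methylbenzoic acid (CNP0210944.0)
Conditions: BCl3 (excess), CH2Cl2, −78 to 0 °C; then H2O
Reagents that add atoms: none
Why: Lewis acid dealkylation; BCl3 chelated between the C2' aldehyde oxygen and the C3' methoxy oxygen should cleave that methyl ether (ortho-carbonyl-assisted demethylation) and also cleave the benzyl ester by benzyl–oxygen scission, while the ring A methyl ester and the diaryl ether persist at 0 °C and no free ring carbon is left to be benzylated.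

**Compound list**

1 | orsellinic acid (2,4-dihydroxy-6-methylbenzoic acid) | Cc1cc(O)cc(O)c1C(=O)O | starting material
2 | benzyl 2,4-dihydroxy-6-methylbenzoate | Cc1cc(O)cc(O)c1C(=O)OCc1ccccc1 | intermediate
3 | benzyl 3-chloro-4,6-dihydroxy-2-methylbenzoate | Cc1c(Cl)c(O)cc(O)c1C(=O)OCc1ccccc1 | intermediate
4 | benzyl 3-chloro-6-hydroxy-4-methoxy-2-methylbenzoate | Cc1c(Cl)c(OC)cc(O)c1C(=O)OCc1ccccc1 | intermediate
5 | methyl 2-chloro-3-oxobutanoate | COC(=O)C(Cl)C(C)=O | starting material
6 | methyl 2-[2-(benzyloxycarbonyl)-4-chloro-5-methoxy-3-methylphenoxy]-3-oxobutanoate (racemic) | COC(=O)C(Oc1cc(OC)c(Cl)c(C)c1C(=O)OCc1ccccc1)C(C)=O | intermediate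
7 | methyl 2-[2-(benzyloxycarbonyl)-4-chloro-5-methoxy-3-methylphenoxy]-2-(2-methyl-1,3-dioxolan-2-yl)acetate (racemic) | COC(=O)C(Oc1cc(OC)c(Cl)c(C)c1C(=O)OCc1ccccc1)C1(C)OCCO1 | intermediate
8 | benzyl 3-chloro-4-methoxy-2-methyl-6-[1-(2-methyl-1,3-dioxolan-2-yl)-2-oxoethoxy]benzoate (racemic) | O=CC(Oc1cc(OC)c(Cl)c(C)c1C(=O)OCc1ccccc1)C1(C)OCCO1 | intermediate
9 | methyl 3-oxopentanoate | CCC(=O)CC(=O)OC | starting material
10 | dilithium dianion of methyl 3-oxopentanoate | [Li+].[Li+].C[CH-]C(=O)[CH-]C(=O)OC | intermediate (not isolated)
11 | methyl 6-[2-(benzyloxycarbonyl)-4-chloro-5-methoxy-3-methylphenoxy]-5-hydroxy-4-methyl-6-(2-methyl-1,3-dioxolan-2-yl)-3-oxohexanoate (diastereomer mixture) | COC(=O)CC(=O)C(C)C(O)C(Oc1cc(OC)c(Cl)c(C)c1C(=O)OCc1ccccc1)C1(C)OCCO1 | intermediate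
12 | methyl 6-[2-(benzyloxycarbonyl)-4-chloro-5-methoxy-3-methylphenoxy]-4-methyl-6-(2-methyl-1,3-dioxolan-2-yl)-3,5-dioxohexanoate (stereoisomer and enol mixture) | COC(=O)CC(=O)C(C)C(=O)C(Oc1cc(OC)c(Cl)c(C)c1C(=O)OCc1ccccc1)C1(C)OCCO1 | intermediate
13 | methyl 6-[2-(benzyloxycarbonyl)-4-chloro-5-methoxy-3-methylphenoxy]-4-methyl-3,5,7-trioxooctanoate (stereoisomer and enol mixture) | COC(=O)CC(=O)C(C)C(=O)C(Oc1cc(OC)c(Cl)c(C)c1C(=O)OCc1ccccc1)C(C)=O | intermediate (not isolated)
14 | methyl 3-[2-(benzyloxycarbonyl)-4-chloro-5-methoxy-3-methylphenoxy]-2-hydroxy-2,5-dimethyl-4,6-dioxocyclohexane-1-carboxylate (stereoisomer mixture) | COC(=O)C1C(=O)C(C)C(=O)C(Oc2cc(OC)c(Cl)c(C)c2C(=O)OCc2ccccc2)C1(C)O | intermediate (not isolated)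
15 | methyl 3-[2-(benzyloxycarbonyl)-4-chloro-5-methoxy-3-methylphenoxy]-4,6-dihydroxy-2,5-dimethylbenzoate | COC(=O)c1c(C)c(Oc2cc(OC)c(Cl)c(C)c2C(=O)OCc2ccccc2)c(O)c(C)c1O | intermediate
16 | methyl 3-[2-(benzyloxycarbonyl)-4-chloro-6-formyl-5-methoxy-3-methylphenoxy]-4,6-dihydroxy-2,5-dimethylbenzoate | COC(=O)c1c(C)c(Oc2c(C=O)c(OC)c(Cl)c(C)c2C(=O)OCc2ccccc2)c(O)c(C)c1O | intermediate
17 | 3-chloro-6-[2,4-dihydroxy-5-(methoxycarbonyl)-3,6-dimethylphenoxy]-5-formyl-4-hydroxy-2-methylbenzoic acid | COC(=O)c1c(C)c(Oc2c(C=O)c(O)c(Cl)c(C)c2C(=O)O)c(O)c(C)c1O | target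

**Summary**

Total step count: 11. Longest linear sequence: 11 steps, from 1 to 17; compounds 5 and 9 are purchased, so there is no side branch.

**Steps most likely to fail**

Step 9. Hydrolysis of the electron-poor dioxolane may be slow, and the 1,3,5-triketone, once free and still in acid, may close through an enol oxygen and dehydrate to a 4-pyranone before the base stage. The fallback makes this O-closure the intended path. Setting out from 12, trifluoroacetic acid in CH2Cl2 at room temperature should remove the dioxolane and cyclodehydrate to the 4-pyranone methyl 2-{5-[2-(benzyloxycarbonyl)-4-chloro-5-methoxy-3-methylphenoxy]-3,6-dimethyl-4-oxo-4H-pyran-2-yl}acetate F1. Heating F1 with Mg(OMe)2 in MeOH should open the pyranone by conjugate addition at its methyl-bearing carbon (Collie-type conversion of a 4-pyranone into a resorcinol) to a magnesium-chelated open-chain polyketo ester. This closes C1 to C2 as in the main route and, after acid work-up, comes back to the route at 15.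

Step 10. Electrophilic attack at C2' may be blocked, because that carbon lies between the bulky aryloxy group and the methoxy group on a ring deactivated by chlorine and the ester, or the Lewis acid may strip the benzyl ester first. The fallback reverses deprotection and formylation so that a free phenol directs the new carbon. Setting out from 15, BBr3 in CH2Cl2 (−78 to 0 °C) should cleave the C3' methyl ether and the benzyl ester to give 3-chloro-6-[2,4-dihydroxy-5-(methoxycarbonyl)-3,6-dimethylphenoxy]-4-hydroxy-2-methylbenzoic acid F2. Magnesium phenoxide ortho-formylation (MgCl2, Et3N, paraformaldehyde, MeCN, reflux; Casnati–Skattebøl conditions) should then place the formyl group at C2', the only ring carbon ortho to a free hydroxyl, and come back to the route at 17.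

Step 4. The carbonate may convert chloride 5 into its unreactive enolate, and the ester-chelated, hindered phenoxide of 4 may then be too slow, so that deacetylation of 5 or of the product takes over. The fallback forms the same C–O bond by carbenoid O–H insertion under neutral conditions. Methyl 2-diazo-3-oxobutanoate F3 is prepared from methyl acetoacetate by diazo transfer (4-acetamidobenzenesulfonyl azide, Et3N, MeCN). Setting out from 4, F3 with catalytic Rh2(OAc)4 in CH2Cl2 at reflux should insert into the phenolic O–H bond and come back to the route at 6.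

**Further compounds**

F1 | step 9 | methyl 2-{5-[2-(benzyloxycarbonyl)-4-chloro-5-methoxy-3-methylphenoxy]-3,6-dimethyl-4-oxo-4H-pyran-2-yl}acetate | COC(=O)CC1=C(C)C(=O)C(Oc2cc(OC)c(Cl)c(C)c2C(=O)OCc2ccccc2)=C(C)O1
F2 | step 10 | 3-chloro-6-[2,4-dihydroxy-5-(methoxycarbonyl)-3,6-dimethylphenoxy]-4-hydroxy-2-methylbenzoic acid | COC(=O)c1c(C)c(Oc2cc(O)c(Cl)c(C)c2C(=O)O)c(O)c(C)c1O
F3 | step 4 | methyl 2-diazo-3-oxobutanoate | COC(=O)C(=[N+]=[N-])C(C)=O
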